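**Retrosynthetic overview**
- The (E)-propenyl group comes from a C-1 aldehyde (Takai olefination). The C-2 acyl bond comes from opening a cis-fused C-1/C-2 γ-lactone with a 3-lithiated 2,4-dimethoxy-5-arylpyridine; the pyridone ring is bought as a pyridine and unmasked last.
- The C3=C4–CH3 unit comes from a C-4 ketone (enol triflate, Negishi methylation) of a trans-decalone lactone.
- Key step: the trans-decalone lactone comes from a flat tetralone lactone, whose toluene-derived benzene ring is hydrogenated all-cis from the face opposite the C-1 arm (sets C-8a and C-7; C-4a is then equilibrated).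
- The tetralone lactone comes from (3-methylphenyl)boronic acid, furan-2(5H)-one and tert-butyl bromoacetate (asymmetric 1,4-addition sets C-1, then alkylation and Friedel–Crafts acylation).
- Ring order: lactone (bought as butenolide), then ring A (Friedel–Crafts onto the arene), then ring B (the arene itself, saturated in the key step).

Assumption: the SMILES is read literally, i.e. (1S,2S,4aS,7S,8aR): a trans-decalin with H-1, H-2, H-7 and H-8a on one face (called β) and H-4a on the other (α), so the propenyl group is axial and cis to the equatorial acyl group; the decalin numbering of the target is used for all intermediates.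

**Route**

Step 1
Reactants: 1 furan-2(5H)-one; 2 (3-methylphenyl)boronic acid
Product: 3 (4R)-4-(3-methylphenyl)oxolan-2-one
Conditions: [Rh(OH)((R)-binap)]2 (3 mol % Rh), dioxane/H2O 10:1, 35 °C
Reagents that add atoms: none
Why: Hayashi–Miyaura rhodium-catalysed asymmetric 1,4-addition; the (R)-BINAP–rhodium aryl species adds to one enantioface of the butenolide (sense taken from the cyclohexenone model, here giving R) and sets C-1, the only stereocentre introduced by a chiral reagent.

Step 2
Reactants: 3 (4R)-4-(3-methylphenyl)oxolan-2-one; 4 tert-butyl bromoacetate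
Product: 6 tert-butyl [(3S,4R)-4-(3-methylphenyl)-2-oxooxolan-3-yl]acetate, via lithium enolate 5 (not isolated)
Conditions: LiN(SiMe3)2, THF, −78 °C; then 4, −78 → −40 °C
Reagents that add atoms: none
Why: Lactone enolate alkylation (SN2); the electrophile enters anti to the β-aryl group and gives the 3,4-trans lactone (C-2 is corrected in step 3).

Step 3
Reactants: 6 tert-butyl [(3S,4R)-4-(3-methylphenyl)-2-oxooxolan-3-yl]acetate
Product: 8 cis-fused tetralone lactone (3aR,9bR)-8-methyl-3a,4-dihydronaphtho[1,2-c]furan-3,5(1H,9bH)-dione, via trans-fused tetralone lactone 7 (not isolated)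
Conditions: Eaton's reagent (P2O5 in MeSO3H), 40 °C; work-up; then DBU (0.2 equiv), THF, 23 °C
Reagents that add atoms: none
Why: Acid removes the tert-butyl group and the acylium ion closes ring A by intramolecular Friedel–Crafts acylation para to the methyl group; DBU then epimerises C-2 (α to the lactone carbonyl) to the less strained cis-fused lactone, leaving C-1 untouched.

Step 4
Reactants: 8 cis-fused tetralone lactone
Product: 10 trans-decalone lactone (H-1/H-2/H-7/H-8a β; H-4a α), via all-cis decalone lactone 9 (not isolated)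
Conditions: H2 (20 bar), Rh(cod)(CAAC)Cl (3 mol %; CAAC = 2-(2,6-diisopropylphenyl)-3,3-dimethyl-2-azaspiro[4.5]dec-1-ylidene), CF3CH2OH, 30 °C; filter; then DBU (0.3 equiv), toluene, 60 °C
Reagents that add atoms: none
Why: Dearomatising, ring-selective hydrogenation of an aryl ketone with a CAAC–rhodium catalyst (ketone and lactone kept); hydrogen is delivered all-cis from the β face, anti to the pseudoaxial C-1–CH2O arm, which sets C-8a and C-7 (and C-4a cis), and DBU equilibration through the C-4 enol then turns C-4a to the trans-decalone because both chair forms of the cis isomer carry a syn-diaxial C/C contact.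

Step 5
Reactants: 10 trans-decalone lactone
Product: 12 Δ3 enol triflate of 10, via lithium enolate 11 (not isolated)
Conditions: LiN(SiMe3)2 (1.05 equiv), THF, −78 °C (ketone added to base); then PhNTf2, −78 → 0 °C
Reagents that add atoms: N-phenylbis(trifluoromethanesulfonimide), FC(F)(F)S(=O)(=O)N(c1ccccc1)S(=O)(=O)C(F)(F)F
Why: Kinetic enolisation at the less substituted α-carbon (C-3 CH2 rather than the ring-fusion C-4a) and O-sulfonylation give the enol triflate with no stereocentre changed.

Step 6
Reactants: 12 Δ3 enol triflate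
Product: 13 decalin lactone with C3=C4–CH3 (C-1–CH2–O–C(=O)–C-2 lactone; H-1/H-2/H-7/H-8a β; H-4a α)
Conditions: Me2Zn (1.5 equiv), Pd(PPh3)4 (5 mol %), THF, 0 → 40 °C
Reagents that add atoms: dimethylzinc, C[Zn]C
Why: Negishi cross-coupling of the enol triflate under zerovalent palladium catalysis installs the C-4 methyl group with the double bond fixed at C3=C4; the neutral conditions keep the β,γ-unsaturated lactone from conjugating or epimerising.

Step 7
Reactants: 14 5-bromo-2,4-dimethoxypyridine; 15 [4-(benzyloxy)phenyl]boronic acid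
Product: 16 5-[4-(benzyloxy)phenyl]-2,4-dimethoxypyridine
Conditions: Pd(dppf)Cl2 (3 mol %), K2CO3, dioxane/H2O, 85 °C
Reagents that add atoms: none
Why: Suzuki–Miyaura coupling at the only C–Br bond builds the 5-arylpyridine.

Step 8
Reactants: 16 5-[4-(benzyloxy)phenyl]-2,4-dimethoxypyridine (1.3 equiv); 13 decalin lactone
Product: 18 keto alcohol (C-1 CH2OH; C-2 aroyl; stereocentres arranged as in 13), via 3-lithiopyridine 17 (not isolated)
Conditions: 16, n-BuLi, THF, −78 → −30 °C; then 13, −78 → −40 °C; aq. NH4Cl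
Reagents that add atoms: none
Why: Directed ortho-lithiation between the two methoxy groups, then acyl substitution on the γ-lactone, gives the aryl ketone and frees the C-1 hydroxymethyl group; the di-ortho-substituted ketone is too hindered for a second addition and no stereocentre is touched.

Step 9
Reactants: 18 keto alcohol
Product: 19 keto aldehyde (C-1 CHO axial; C-2 aroyl)
Conditions: Dess–Martin periodinane, NaHCO3, CH2Cl2, 0 → 23 °C
Reagents that add atoms: none
Why: Dess–Martin oxidation of the primary alcohol under buffered, non-basic conditions, so the axial C-1 formyl group does not epimerise.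

Step 10
Reactants: 19 keto aldehyde
Product: 20 protected target {5-[4-(benzyloxy)phenyl]-2,4-dimethoxypyridin-3-yl}[(1S,2S,4aS,7S,8aR)-4,7-dimethyl-1-[(E)-prop-1-enyl]-1,2,4a,5,6,7,8,8a-octahydronaphthalen-2-yl]methanone
Conditions: CrCl2 (8 equiv), CH3CHI2 (2.5 equiv), THF, 23 °C
Reagents that add atoms: 1,1-diiodoethane, CC(I)I
Why: Takai–Utimoto olefination; the geminal dichromium reagent adds to the aldehyde only (not the hindered ketone) and eliminates to the (E)-alkene without base, so C-1 and C-2 keep their configuration.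

Step 11
Reactants: 20 protected target
Product: 22 target 4-hydroxy-5-(4-hydroxyphenyl)-3-[(1S,2S,4aS,7S,8aR)-4,7-dimethyl-1-[(E)-prop-1-enyl]-1,2,4a,5,6,7,8,8a-octahydronaphthalene-2-carbonyl]pyridin-2(1H)-one, via tris(trimethylsilyl) ether 21 (not isolated)
Conditions: Me3SiI (6 equiv), CHCl3, 0 → 23 °C; then MeOH
Reagents that add atoms: none
Why: Iodotrimethylsilane dealkylation (iodide SN2 on the silyl-activated ethers) cleaves the benzyl ether, the 2-methoxypyridine and the vinylogous-ester 4-methoxy group at room temperature, conditions that di- and trisubstituted alkenes normally tolerate, and methanolysis of the silyl ethers releases the 4-hydroxy-2-pyridone.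

**Compound list**
1 | furan-2(5H)-one | O=C1OCC=C1 | starting material
2 | (3-methylphenyl)boronic acid | Cc1cccc(B(O)O)c1 | starting material
3 | (4R)-4-(3-methylphenyl)oxolan-2-one | O=C1OC[C@@H](c2cccc(C)c2)C1 | intermediate
4 | tert-butyl bromoacetate | CC(C)(C)OC(=O)CBr | starting material
5 | lithium enolate of 3 (not isolated) | [Li]OC1=C[C@H](c2cccc(C)c2)CO1 | intermediate
6 | tert-butyl [(3S,4R)-4-(3-methylphenyl)-2-oxooxolan-3-yl]acetate (3,4-trans) | O=C1OC[C@@H](c2cccc(C)c2)[C@@H]1CC(=O)OC(C)(C)C | intermediate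
7 | trans-fused tetralone lactone, (3aS,9bR)-8-methyl-3a,4-dihydronaphtho[1,2-c]furan-3,5(1H,9bH)-dione (not isolated) | O=C3OC[C@H]1c2cc(C)ccc2C(=O)C[C@@H]13 | intermediate
8 | cis-fused tetralone lactone, (3aR,9bR)-8-methyl-3a,4-dihydronaphtho[1,2-c]furan-3,5(1H,9bH)-dione | O=C3OC[C@H]1c2cc(C)ccc2C(=O)C[C@H]13 | intermediate
9 | all-cis decalone lactone: 7-methyl-4-oxodecalin with lactone C-1–CH2–O–C(=O)–C-2; H-1, H-2, H-4a, H-7, H-8a all β (not isolated) | O=C3OC[C@H]1[C@H]2C[C@@H](C)CC[C@H]2C(=O)C[C@H]13 | intermediate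
10 | trans-decalone lactone: as 9 but H-4a α | O=C3OC[C@H]1[C@H]2C[C@@H](C)CC[C@@H]2C(=O)C[C@H]13 | intermediate
11 | lithium Δ3-enolate of 10 (not isolated) | O=C3OC[C@H]1[C@H]2C[C@@H](C)CC[C@@H]2C(O[Li])=C[C@H]13 | intermediate
12 | Δ3 enol triflate of 10 (C-4 OTf, C3=C4) | O=C3OC[C@H]1[C@H]2C[C@@H](C)CC[C@@H]2C(OS(=O)(=O)C(F)(F)F)=C[C@H]13 | intermediate
13 | decalin lactone: 4,7-dimethyl-Δ3-octalin with lactone C-1–CH2–O–C(=O)–C-2; H-1, H-2, H-7, H-8a β, H-4a α | O=C3OC[C@H]1[C@H]2C[C@@H](C)CC[C@@H]2C(C)=C[C@H]13 | intermediate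
14 | 5-bromo-2,4-dimethoxypyridine | COc1cc(OC)c(Br)cn1 | starting material
15 | [4-(benzyloxy)phenyl]boronic acid | OB(O)c1ccc(OCc2ccccc2)cc1 | starting material
16 | 5-[4-(benzyloxy)phenyl]-2,4-dimethoxypyridine | COc1cc(OC)c(cn1)-c1ccc(OCc2ccccc2)cc1 | intermediate
17 | 5-[4-(benzyloxy)phenyl]-3-lithio-2,4-dimethoxypyridine (not isolated) | [Li]c1c(OC)ncc(-c2ccc(OCc3ccccc3)cc2)c1OC | intermediate
18 | keto alcohol: 1-(hydroxymethyl)-4,7-dimethyl-Δ3-octalin-2-yl 5-[4-(benzyloxy)phenyl]-2,4-dimethoxypyridin-3-yl ketone, stereocentres arranged as in 13 | OC[C@H]1[C@H]2C[C@@H](C)CC[C@@H]2C(C)=C[C@H]1C(=O)c1c(OC)ncc(-c2ccc(OCc3ccccc3)cc2)c1OC | intermediate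
19 | keto aldehyde: as 18 with C-1 CHO | O=C[C@H]1[C@H]2C[C@@H](C)CC[C@@H]2C(C)=C[C@H]1C(=O)c1c(OC)ncc(-c2ccc(OCc3ccccc3)cc2)c1OC | intermediate
20 | protected target: {5-[4-(benzyloxy)phenyl]-2,4-dimethoxypyridin-3-yl}[(1S,2S,4aS,7S,8aR)-4,7-dimethyl-1-[(E)-prop-1-enyl]-1,2,4a,5,6,7,8,8a-octahydronaphthalen-2-yl]methanone | C/C=C/[C@H]1[C@H]2C[C@@H](C)CC[C@@H]2C(C)=C[C@H]1C(=O)c1c(OC)ncc(-c2ccc(OCc3ccccc3)cc2)c1OC | intermediate
21 | tris(trimethylsilyl) ether of the target (2-O, 4-O and phenol O silylated; not isolated) | C/C=C/[C@H]1[C@H]2C[C@@H](C)CC[C@@H]2C(C)=C[C@H]1C(=O)c1c(O[Si](C)(C)C)ncc(-c2ccc(O[Si](C)(C)C)cc2)c1O[Si](C)(C)C | intermediate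
22 | 4-hydroxy-5-(4-hydroxyphenyl)-3-[(1S,2S,4aS,7S,8aR)-4,7-dimethyl-1-[(E)-prop-1-enyl]-1,2,4a,5,6,7,8,8a-octahydronaphthalene-2-carbonyl]pyridin-2(1H)-one | C/C=C/[C@H]1[C@H]2C[C@@H](C)CC[C@@H]2C(C)=C[C@H]1C(=O)c1c(O)c(-c2ccc(O)cc2)c[nH]c1=O | target

**Step count**
Total: 11 steps. Longest linear sequence: 10 steps (steps 1–6 and 8–11); step 7 is the convergent branch.

**Three steps most likely to fail**

Step 4 (arene hydrogenation). The risks are reduction of the aryl ketone alongside the ring and incomplete face or cis selectivity on a trisubstituted, acyl-deactivated arene. The face selectivity directed by the C-1 arm is a prediction, not a demonstrated result. Fallback, setting out from 8: give up ketone retention and hydrogenate exhaustively over Rh/Al2O3 (H2 60 bar, iPrOH, 50 °C), which reduces ring and carbonyl to the all-cis hydroxy lactone F1 (C-4 carbinol epimers, both usable). Dess–Martin re-oxidation of F1 returns the route at the all-cis decalone lactone 9, which is equilibrated with DBU to 10 as in step 4.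

Step 8 (aryllithium on the lactone). C-2–H of 13 is allylic and α to the lactone carbonyl, so the hindered aryllithium 17 may act as a base (epimerisation at C-2, double-bond shift) or add slowly; adding LaCl3·2LiCl before 13 is a minor adjustment to try first. Fallback, setting out from 13: lower the electrophile to the aldehyde level. Reduction with iBu2AlH (CH2Cl2, −78 °C) gives the lactol F2. Excess 17 (2.5 equiv, THF, −78 → 0 °C) opens the lactolate and adds to the aldehyde form to give the diol F3 (carbinol epimers). Dess–Martin periodinane (3 equiv, NaHCO3) oxidises both hydroxyl groups and returns the route at the keto aldehyde 19, so step 9 is absorbed.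

Step 11 (global ether cleavage). Me3SiI or adventitious HI could add to the alkenes, move the C3=C4 double bond into conjugation, or epimerise C-2. Fallback, setting out from 20: replace the one-pot electrophilic cleavage by an orthogonal two-stage unmasking. Chelation-assisted nucleophilic demethylation with MgI2·OEt2 (toluene, 60 °C) removes the two pyridyl methyl groups flanking the ketone and gives the O-benzyl pyridone F4. The remaining benzyl ether is then cut at −78 °C with BCl3 and pentamethylbenzene (CH2Cl2), returning the route at the target 22.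

**Further compounds**
F1 | step 4 | all-cis 4-hydroxy-7-methyldecalin lactone (C-1–CH2–O–C(=O)–C-2; C-4 carbinol epimers) | O=C3OC[C@H]1[C@H]2C[C@@H](C)CC[C@H]2C(O)C[C@H]13
F2 | step 8 | lactol of 13 (C-2–CH(OH)–O–CH2–C-1; anomers) | OC3OC[C@H]1[C@H]2C[C@@H](C)CC[C@@H]2C(C)=C[C@H]13
F3 | step 8 | diol: C-1 CH2OH and C-2 CH(OH)-aryl (aryl = 5-[4-(benzyloxy)phenyl]-2,4-dimethoxypyridin-3-yl; carbinol epimers) | OC[C@H]1[C@H]2C[C@@H](C)CC[C@@H]2C(C)=C[C@H]1C(O)c1c(OC)ncc(-c2ccc(OCc3ccccc3)cc2)c1OC
F4 | step 11 | 5-[4-(benzyloxy)phenyl]-4-hydroxy-3-[(1S,2S,4aS,7S,8aR)-4,7-dimethyl-1-[(E)-prop-1-enyl]-1,2,4a,5,6,7,8,8a-octahydronaphthalene-2-carbonyl]pyridin-2(1H)-one | C/C=C/[C@H]1[C@H]2C[C@@H](C)CC[C@@H]2C(C)=C[C@H]1C(=O)c1c(O)c(-c2ccc(OCc3ccccc3)cc2)c[nH]c1=O
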